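**Assumptions**
- Commercially available genipin, (1R,4aS,7aS) (compound 1), is accepted as the starting chiron. Both rings and the cis-fused C5/C9 stereocentres (S,S, matching the target) are already present.
- The C1 anomer of intermediates 3–14 is an unspecified mixture. It is reset in Step 8.
- The tartrate enantiomer in Step 2 was chosen by mapping the ring onto the Sharpless mnemonic. That mapping is my own derivation, not checked against a literature example.

**Retrosynthetic overview**
1. Target 20 comes from C11 acylation of 17, which comes from 16 by TES removal. Step 11 removes the C8/C10 silylene last.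
2. The C1 acylal (1β-OiVal) is set late by a new Lewis-acid acyloxy-demethoxylation of the 1-OMe acetal 14. The acetal caps the lactol so it survives the hydride step.
3. The 7β-OAc / 8α-OH / 10-OH pattern comes from α-face Sharpless epoxidation of genipin's C7=C8 allylic alcohol. A Ti-mediated anti opening with AcOH at C7 follows.
4. The C11 CH2OH comes from reducing genipin's C4 methyl ester. Neither ring has to be built.

**Route**

Step 1
Reactants: 1 genipin; 2 methanol
Product: 3, 1-O-methylgenipin (1-OMe acetal, C1 anomeric mixture)
Conditions: MeOH, PPTS (0.1 equiv), 23 °C, 12 h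
Reagents that add atoms: methanol, CO
Why: Fischer glycosidation (acid-catalysed acetalisation) caps the lactol as a methyl acetal so that hydride later cannot open it; C1 is only temporary here.

Step 2
Reactants: 3; 4 tert-butyl hydroperoxide
Product: 5, 7α,8α-epoxy-10-ol (C11 ester and 1-OMe retained)
Conditions: Ti(OiPr)4 (1.0 equiv), D-(−)-diethyl tartrate (1.2 equiv), TBHP (2 equiv, 5.5 M in decane), 4 Å MS, CH2Cl2, −20 °C
Reagents that add atoms: TBHP, CC(C)(C)OO (transfers one O)
Why: Sharpless asymmetric epoxidation; the C10 allylic alcohol binds the Ti–tartrate, and the D-(−) ligand directs O-transfer to the concave α-face by the mnemonic. This sets C7 and C8 with C8–O α and C10 β, while the push-pull C3=C4 olefin is not oxidised.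

Step 3
Reactants: 5; 6 acetic acid
Product: 7, 7β-acetoxy-8α,10-dihydroxy-1-OMe ester
Conditions: Ti(OiPr)4 (1.5 equiv), AcOH (10 equiv), CH2Cl2, 0→23 °C
Reagents that add atoms: acetic acid, CC(=O)O
Why: Caron–Sharpless Ti(OiPr)4-promoted C3-selective epoxide opening; AcO⁻ attacks C7 (secondary, not the quaternary C8) from the β-face with inversion, which sets 7β-OAc and leaves 8α-OH.

Step 4
Reactants: 7; 8 di-tert-butylsilyl bis(triflate)
Product: 9, 8,10-O-di-tert-butylsilylene derivative
Conditions: (tBu)2Si(OTf)2 (1.2 equiv), 2,6-lutidine (4 equiv), CH2Cl2/DMF 4:1, −40→0 °C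
Reagents that add atoms: (tBu)2Si(OTf)2, CC(C)(C)[Si](OS(=O)(=O)C(F)(F)F)(OS(=O)(=O)C(F)(F)F)C(C)(C)C
Why: Silylene formation masks the tertiary C8-OH and primary C10-OH together, which prevents their acylation and O→O acyl migration later, and it is removable by fluoride in the last step.

Step 5
Reactants: 9
Product: 10, C7-OH / C11-OH (the C11 ester reduced to CH2OH, the acetate cleaved)
Conditions: DIBAL-H (6 equiv), CH2Cl2, −78→0 °C; Rochelle salt work-up
Reagents that add atoms: none
Why: DIBAL reduction converts the vinylogous-carbonate ester to the allylic alcohol, which avoids any later ester-to-alcohol problem at C11; the acetal and silylene are inert at low temperature and no stereocentre is touched.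

Step 6
Reactants: 10; 11 triethylsilyl chloride
Product: 12, C11-OTES ether
Conditions: TESCl (1.1 equiv), imidazole (2.5 equiv), CH2Cl2, −20 °C
Reagents that add atoms: TESCl, CC[Si](Cl)(CC)CC
Why: Silylation is selective for the unhindered primary C11-OH over the C7-OH, which sits next to the quaternary C8.

Step 7
Reactants: 12; 13 acetic anhydride
Product: 14, C7-OAc
Conditions: Ac2O (5 equiv), DMAP (0.3 equiv), pyridine, CH2Cl2, 23 °C
Reagents that add atoms: Ac2O, CC(=O)OC(C)=O
Why: DMAP-catalysed acetylation re-installs the 7β-OAc with retention, since no bond to C7 is broken.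

Step 8
Reactants: 14; 15 isovaleric anhydride
Product: 16, 1β-isovaleryloxy acylal (1-OMe exchanged)
Conditions: (iPrCH2CO)2O (3 equiv), TMSOTf (0.1 equiv), CH2Cl2, −40 °C, 1 h; Et3N quench
Reagents that add atoms: isovaleric anhydride, CC(C)CC(=O)OC(=O)CC(C)C
Why: Proposed new method: TMSOTf ionises the 1-OMe O,O-acetal to the O2=C1 oxocarbenium, isovalerate from the anhydride captures it, and the acylal re-ionises reversibly under the Lewis acid so that the anomeric effect funnels the anomer mixture to the natural pseudo-axial 1β (1S) acylal, with methyl isovalerate as by-product. The closest known reaction is acetolysis of methyl glycosides (Ac2O / Lewis acid → glycosyl acetates). It is new here because the substrate is an acid-labile enol-ether-containing acetal carrying an allylic silyl ether, and it converts a C1 anomeric mixture into the single C1 stereocentre.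

Step 9
Reactants: 16
Product: 17, C11-OH
Conditions: HF·pyridine (buffered with excess pyridine), THF, 0 °C, 30 min
Reagents that add atoms: none
Why: The primary TES ether is removed selectively by fluoride, while the silylene, acylal and acetate survive under these buffered, cold conditions.

Step 10
Reactants: 17; 18 isovaleryl chloride
Product: 19, C11-O-isovalerate (silylene still on)
Conditions: iPrCH2COCl (1.5 equiv), pyridine (5 equiv), DMAP (cat.), CH2Cl2, 0 °C
Reagents that add atoms: isovaleryl chloride, CC(C)CC(=O)Cl
Why: Schotten–Baumann-type acylation of the primary allylic alcohol; no stereocentre is affected and the C8/C10 oxygens are masked.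

Step 11
Reactants: 19
Product: 20, target
Conditions: HF·pyridine, pyridine, THF, 23 °C, 12 h
Reagents that add atoms: none
Why: Fluoride cleaves the di-tert-butylsilylene under non-basic conditions, which minimises 7-OAc→10-OH acyl migration and gives the free 8α-OH and 10-OH of the target.

**Compound list**

| No. | Name | SMILES | Role |
|---|---|---|---|
| 1 | genipin | OCC1=CC[C@@H]2C(C(=O)OC)=CO[C@@H](O)[C@H]12 | starting material |
| 2 | methanol | CO | starting material (reagent) |
| 3 | 1-O-methylgenipin (C1 mixture) | OCC1=CC[C@@H]2C(C(=O)OC)=CO[CH](OC)[C@H]12 | intermediate |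
| 4 | tert-butyl hydroperoxide | CC(C)(C)OO | starting material (reagent) |
| 5 | 7α,8α-epoxy-10-ol, 1-OMe, C11 methyl ester | OC[C@@]12O[C@@H]1C[C@@H]3C(C(=O)OC)=CO[CH](OC)[C@H]23 | intermediate |
| 6 | acetic acid | CC(=O)O | starting material (reagent) |
| 7 | 7β-OAc-8α,10-diol, 1-OMe, C11 methyl ester | CC(=O)O[C@H]1C[C@@H]2C(C(=O)OC)=CO[CH](OC)[C@@H]2[C@@]1(O)CO | intermediate |
| 8 | di-tert-butylsilyl bis(triflate) | CC(C)(C)[Si](OS(=O)(=O)C(F)(F)F)(OS(=O)(=O)C(F)(F)F)C(C)(C)C | starting material (reagent) |
| 9 | 8,10-O-di-tert-butylsilylene derivative | CC(=O)O[C@H]1C[C@@H]2C(C(=O)OC)=CO[CH](OC)[C@@H]2[C@@]1(O[Si]3(C(C)(C)C)C(C)(C)C)CO3 | intermediate |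
| 10 | 7-OH, C11-OH, 1-OMe, silylene | O[C@H]1C[C@@H]2C(CO)=CO[CH](OC)[C@@H]2[C@@]1(O[Si]3(C(C)(C)C)C(C)(C)C)CO3 | intermediate |
| 11 | triethylsilyl chloride | CC[Si](Cl)(CC)CC | starting material (reagent) |
| 12 | C11-OTES, 7-OH, 1-OMe, silylene | O[C@H]1C[C@@H]2C(CO[Si](CC)(CC)CC)=CO[CH](OC)[C@@H]2[C@@]1(O[Si]3(C(C)(C)C)C(C)(C)C)CO3 | intermediate |
| 13 | acetic anhydride | CC(=O)OC(C)=O | starting material (reagent) |
| 14 | 7-OAc, C11-OTES, 1-OMe, silylene | CC(=O)O[C@H]1C[C@@H]2C(CO[Si](CC)(CC)CC)=CO[CH](OC)[C@@H]2[C@@]1(O[Si]3(C(C)(C)C)C(C)(C)C)CO3 | intermediate |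
| 15 | isovaleric anhydride | CC(C)CC(=O)OC(=O)CC(C)C | starting material (reagent) |
| 16 | 1β-OiVal acylal, C11-OTES, silylene | CC(=O)O[C@H]1C[C@@H]2C(CO[Si](CC)(CC)CC)=CO[C@@H](OC(=O)CC(C)C)[C@@H]2[C@@]1(O[Si]3(C(C)(C)C)C(C)(C)C)CO3 | intermediate |
| 17 | C11-OH acylal, silylene | CC(=O)O[C@H]1C[C@@H]2C(CO)=CO[C@@H](OC(=O)CC(C)C)[C@@H]2[C@@]1(O[Si]3(C(C)(C)C)C(C)(C)C)CO3 | intermediate |
| 18 | isovaleryl chloride | CC(C)CC(=O)Cl | starting material (reagent) |
| 19 | bis-isovalerate, silylene | CC(=O)O[C@H]1C[C@@H]2C(COC(=O)CC(C)C)=CO[C@@H](OC(=O)CC(C)C)[C@@H]2[C@@]1(O[Si]3(C(C)(C)C)C(C)(C)C)CO3 | intermediate |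
| 20 | target | CC(=O)O[C@H]1C[C@@H]2C(COC(=O)CC(C)C)=CO[C@@H](OC(=O)CC(C)C)[C@@H]2[C@@]1(O)CO | target |

**Totals:** 11 steps; longest linear sequence 11 steps (from genipin).

**Three steps most likely to fail**
1. **Step 8 (proposed new method).** The Lewis acid may ionise the allylic C11-OTES or the enol ether instead of the C1 acetal, or the anomeric selectivity may be poor.
   Fallback (known chemistry): hydrolyse the 1-OMe of 14 or 12 with Amberlyst-15 in THF/H2O at 0 °C to the lactol, then acylate it with isovaleryl chloride/pyridine and separate the anomers.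
2. **Step 2.** The tartrate-directed epoxidation may be mismatched with the convex-face bias of the cis-fused bicycle, or my tartrate assignment may be wrong.
   Fallback (changes approach): epoxidise from the convex β-face with VO(acac)2/TBHP, then do a base-mediated Payne rearrangement and hydroxide opening at C10. This gives the same 7β,8α,10-triol, which joins the route at the silylene protection (Step 4).
3. **Step 5.** DIBAL may not reduce the deactivated vinylogous carbonate cleanly, or it may ionise the acetal or allylic alcohol.
   Fallback (changes approach): saponify the ester with LiOH in THF/H2O, then reduce the acid via the mixed anhydride (iBuOCOCl, NMM; then NaBH4) to give 10.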